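## Retrosynthetic overview

1. Enone C=C: Claisen–Schmidt disconnection to 4-hydroxybenzaldehyde (ring B, bought) and a 6-acetyl-5,8-dihydroxy-2H-chromene.
2. C8–OH: introduced late by para-hydroxylation (Elbs) of the 5-hydroxychromene.
3. Pyran ring and C2 (S): the C2–O bond comes from an oxidative dearomatisation of a 3-allylated resorcinol ketone to an o-quinone methide, which closes by oxa-6π under a chiral Brønsted acid.
4. Aryl–allyl bond: Pd-catalysed C-allylation of 2',4'-dihydroxyacetophenone (ring A, bought) with 7-hydroxy-6,7-dihydrogeranyl acetate, made from geranyl acetate by Mukaiyama hydration.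
5. Ring order: rings A and B are bought; the pyran ring is the only ring formed (step 3).

Assumption: the sense of induction of the chiral acid in step 3 cannot be predicted with certainty; the (R)-catalyst is written and, if it gives the (R)-chromene, its mirror image is used with nothing else changed.

## Route

Step 1
Reactants: 1 geranyl acetate [(2E)-3,7-dimethylocta-2,6-dien-1-yl acetate]
Product: 2 (2E)-7-hydroxy-3,7-dimethyloct-2-en-1-yl acetate
Conditions: Co(acac)2 (20 mol %), PhSiH3 (2.2 equiv), O2 (1 atm), THF, rt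
Reagents that add atoms: dioxygen, O=O
Why: Mukaiyama hydration (cobalt hydride hydrogen-atom transfer, then O2 trapping of the tertiary radical) is Markovnikov-selective and takes the electron-rich isopropylidene alkene in preference to the inductively deactivated allylic-acetate alkene, whose E geometry is untouched.

Step 2
Reactants: 2 (2E)-7-hydroxy-3,7-dimethyloct-2-en-1-yl acetate; 3 2',4'-dihydroxyacetophenone (2.5 equiv, excess recovered)
Product: 5 1-{2,4-dihydroxy-3-[(2E)-7-hydroxy-3,7-dimethyloct-2-en-1-yl]phenyl}ethan-1-one, via aryl allyl ether 4 (not isolated)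
Conditions: Pd(PPh3)4 (5 mol %), K2CO3 (1.1 equiv), 1,4-dioxane, 80 °C, 16 h
Reagents that add atoms: none
Why: Tsuji–Trost allylation under thermodynamic control, in which the π-allylpalladium from 2 first O-allylates the acidic 4'-OH to ether 4, this ether re-ionises at 80 °C, and irreversible linear C-allylation at C3' (the carbon flanked by both oxygens) drains the equilibrium with the E alkene kept.

Step 3
Reactants: 5 1-{2,4-dihydroxy-3-[(2E)-7-hydroxy-3,7-dimethyloct-2-en-1-yl]phenyl}ethan-1-one
Product: 7 1-[(2S)-5-hydroxy-2-(4-hydroxy-4-methylpentyl)-2-methyl-2H-chromen-6-yl]ethan-1-one, via o-quinone methide 6 (not isolated)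
Conditions: DDQ (1.05 equiv), (R)-3,3'-bis(2,4,6-triisopropylphenyl)-1,1'-binaphthyl-2,2'-diyl N-triflylphosphoramide (10 mol %), 4 Å MS, toluene, 0 °C
Reagents that add atoms: none
Why: Proposed new method: acid-activated DDQ abstracts hydride from the doubly activated benzylic–allylic CH2 and so dearomatises the resorcinol ring to o-quinone methide 6, which is formed hydrogen-bonded or ion-paired to the chiral phosphoramide and closes onto the non-chelated 4'-oxygen by oxa-6π electrocyclisation, restoring aromaticity and setting C2 as S inside the chiral pocket; the closest known reactions are the racemic DDQ cyclisation of o-prenylphenols to 2,2-dimethyl-2H-chromenes (same regiochemistry, chelated OH untouched), the chiral N-triflylphosphoramide-catalysed ring closure of o-hydroxystyryl carbinols to 2,2-disubstituted 2H-chromenes through the same contact ion pair, and chiral phosphoric acid-catalysed 6π electrocyclisations, and because uncatalysed DDQ oxidation of this acyl-deactivated phenol normally needs heating, the acid-bound pathway should dominate at 0 °C.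

Step 4
Reactants: 7 1-[(2S)-5-hydroxy-2-(4-hydroxy-4-methylpentyl)-2-methyl-2H-chromen-6-yl]ethan-1-one
Product: 9 1-[(2S)-5,8-dihydroxy-2-(4-hydroxy-4-methylpentyl)-2-methyl-2H-chromen-6-yl]ethan-1-one, via aryl sulfate 8 (not isolated)
Conditions: K2S2O8 (1.2 equiv), 2 M aq KOH, pyridine, 10 °C to rt, 24 h; then 2 M HCl, THF, 45 °C
Reagents that add atoms: potassium peroxodisulfate, [K+].[K+].[O-]S(=O)(=O)OOS(=O)(=O)[O-]
Why: Elbs persulfate oxidation, in which the 5-phenoxide is attacked by peroxodisulfate at its only free para position (C8) to give aryl sulfate 8, and mild acid hydrolysis then frees the hydroquinone without touching C2.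

Step 5
Reactants: 9 1-[(2S)-5,8-dihydroxy-2-(4-hydroxy-4-methylpentyl)-2-methyl-2H-chromen-6-yl]ethan-1-one; 10 4-hydroxybenzaldehyde (1.2 equiv)
Product: 12 (2E)-1-[(2S)-5,8-dihydroxy-2-(4-hydroxy-4-methylpentyl)-2-methyl-2H-chromen-6-yl]-3-(4-hydroxyphenyl)prop-2-en-1-one, via aldol adduct 11 (not isolated)
Conditions: 50% aq KOH, EtOH, degassed, Ar, rt, 48 h; then 1 M HCl to pH 5, 0 °C
Reagents that add atoms: none
Why: Claisen–Schmidt condensation, in which the methyl ketone enolate adds to the aldehyde and aldol 11 loses water by E1cB to the conjugated E-enone, the 2'-hydroxychalcone staying open through its hydrogen-bonded carbonyl and no stereocentre being touched.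

## Compound list

1 | geranyl acetate, (2E)-3,7-dimethylocta-2,6-dien-1-yl acetate | CC(=O)OC/C=C(\C)CCC=C(C)C | starting material
2 | (2E)-7-hydroxy-3,7-dimethyloct-2-en-1-yl acetate | CC(=O)OC/C=C(\C)CCCC(C)(C)O | intermediate
3 | 2',4'-dihydroxyacetophenone | CC(=O)c1ccc(O)cc1O | starting material
4 | 1-{2-hydroxy-4-[(2E)-7-hydroxy-3,7-dimethyloct-2-en-1-yl]oxyphenyl}ethan-1-one (aryl allyl ether) | CC(=O)c1ccc(OC/C=C(\C)CCCC(C)(C)O)cc1O | intermediate (not isolated)
5 | 1-{2,4-dihydroxy-3-[(2E)-7-hydroxy-3,7-dimethyloct-2-en-1-yl]phenyl}ethan-1-one | CC(=O)c1ccc(O)c(C/C=C(\C)CCCC(C)(C)O)c1O | intermediate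
6 | (6Z)-4-acetyl-5-hydroxy-6-[(2E)-7-hydroxy-3,7-dimethyloct-2-en-1-ylidene]cyclohexa-2,4-dien-1-one (o-quinone methide) | CC(=O)C1=C(O)/C(=C/C=C(\C)CCCC(C)(C)O)C(=O)C=C1 | intermediate (not isolated)
7 | 1-[(2S)-5-hydroxy-2-(4-hydroxy-4-methylpentyl)-2-methyl-2H-chromen-6-yl]ethan-1-one | CC(C)(O)CCC[C@@]1(C)C=Cc2c(O)c(C(C)=O)ccc2O1 | intermediate
8 | potassium (2S)-6-acetyl-5-hydroxy-2-(4-hydroxy-4-methylpentyl)-2-methyl-2H-chromen-8-yl sulfate | CC(C)(O)CCC[C@@]1(C)C=Cc2c(O)c(C(C)=O)cc(OS(=O)(=O)[O-])c2O1.[K+] | intermediate (not isolated)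
9 | 1-[(2S)-5,8-dihydroxy-2-(4-hydroxy-4-methylpentyl)-2-methyl-2H-chromen-6-yl]ethan-1-one | CC(C)(O)CCC[C@@]1(C)C=Cc2c(O)c(C(C)=O)cc(O)c2O1 | intermediate
10 | 4-hydroxybenzaldehyde | O=Cc1ccc(O)cc1 | starting material
11 | 1-[(2S)-5,8-dihydroxy-2-(4-hydroxy-4-methylpentyl)-2-methyl-2H-chromen-6-yl]-3-hydroxy-3-(4-hydroxyphenyl)propan-1-one (both carbinol epimers) | CC(C)(O)CCC[C@@]1(C)C=Cc2c(O)c(C(=O)CC(O)c3ccc(O)cc3)cc(O)c2O1 | intermediate (not isolated)
12 | (2E)-1-[(2S)-5,8-dihydroxy-2-(4-hydroxy-4-methylpentyl)-2-methyl-2H-chromen-6-yl]-3-(4-hydroxyphenyl)prop-2-en-1-one | CC(C)(O)CCC[C@@]1(C)C=Cc2c(O)c(C(=O)/C=C/c3ccc(O)cc3)cc(O)c2O1 | target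

## Step count and risks

Total steps: 5. Longest linear sequence: 5 steps (1 → 2 → 5 → 7 → 9 → 12).

**Step 3 (most likely to fail).** The enantioselectivity rests on the o-quinone methide closing while bound to the chiral acid; a free o-quinone methide would close racemically. The side-chain tertiary OH can also trap the cation as a tetrahydropyranyl ether, though that ether should re-ionise under the acid. The fallback sets out from 5 and comes back at 7, and moves the enantio-determining event to alkene-face selection. A chiral Lewis-base-catalysed sulfenoetherification (N-(phenylsulfanyl)phthalimide, MsOH, BINAM-derived selenophosphoramide catalyst of the required hand, CH2Cl2, −20 °C) forms the thiiranium ion on one face of the E alkene. The 4'-OH opens it anti at the tertiary carbon to give 1-[(2S,3R)-5-hydroxy-2-(4-hydroxy-4-methylpentyl)-2-methyl-3-(phenylsulfanyl)-3,4-dihydro-2H-chromen-6-yl]ethan-1-one F3. Oxidation with mCPBA (1.0 equiv, CH2Cl2, −78 °C) gives 1-[(2S,3R)-5-hydroxy-2-(4-hydroxy-4-methylpentyl)-2-methyl-3-(phenylsulfinyl)-3,4-dihydro-2H-chromen-6-yl]ethan-1-one F4. Thermal syn-elimination toward the benzylic C4–H (toluene, NaHCO3, 90 °C) then gives 7.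

**Step 2.** O-allylation may persist, and C5' may compete with C3'. The fallback sets out from 3 and 2 and comes back at 5, with the site fixed by a halide. Iodination of 3 between the two hydroxyls (I2, HIO3, aq EtOH, rt) gives 1-(2,4-dihydroxy-3-iodophenyl)ethan-1-one F1. Allylic borylation of 2 (B2pin2, Pd2(dba)3, DMSO, 50 °C) gives 2-[(2E)-7-hydroxy-3,7-dimethyloct-2-en-1-yl]-4,4,5,5-tetramethyl-1,3,2-dioxaborolane F2. Suzuki–Miyaura coupling of the two (Pd(OAc)2, bulky biarylphosphine chosen for coupling at the boron-bearing carbon, K3PO4, THF–H2O, 40 °C) gives 5.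

**Step 4.** Elbs oxidations are low-yielding, persulfate may attack the chromene alkene, and the acid hydrolysis threatens the tertiary alcohol. The fallback sets out from 7 and comes back at 9, and goes through a quinone under neutral conditions. Teuber oxidation with (KSO3)2NO (Fremy's salt) in KH2PO4-buffered acetone–water at rt gives (2S)-6-acetyl-2-(4-hydroxy-4-methylpentyl)-2-methyl-2H-chromene-5,8-dione F5. Reduction with Na2S2O4 in EtOAc–water gives 9.

## Further compounds

F1 | step 2 | 1-(2,4-dihydroxy-3-iodophenyl)ethan-1-one | CC(=O)c1ccc(O)c(I)c1O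
F2 | step 2 | 2-[(2E)-7-hydroxy-3,7-dimethyloct-2-en-1-yl]-4,4,5,5-tetramethyl-1,3,2-dioxaborolane | CC(C)(O)CCC/C(C)=C/CB1OC(C)(C)C(C)(C)O1
F3 | step 3 | 1-[(2S,3R)-5-hydroxy-2-(4-hydroxy-4-methylpentyl)-2-methyl-3-(phenylsulfanyl)-3,4-dihydro-2H-chromen-6-yl]ethan-1-one | CC(C)(O)CCC[C@@]1(C)[C@H](Sc3ccccc3)Cc2c(O)c(C(C)=O)ccc2O1
F4 | step 3 | 1-[(2S,3R)-5-hydroxy-2-(4-hydroxy-4-methylpentyl)-2-methyl-3-(phenylsulfinyl)-3,4-dihydro-2H-chromen-6-yl]ethan-1-one (both sulfur epimers) | CC(C)(O)CCC[C@@]1(C)[C@H](S(=O)c3ccccc3)Cc2c(O)c(C(C)=O)ccc2O1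
F5 | step 4 | (2S)-6-acetyl-2-(4-hydroxy-4-methylpentyl)-2-methyl-2H-chromene-5,8-dione | CC(C)(O)CCC[C@@]1(C)C=CC2=C(O1)C(=O)C=C(C(C)=O)C2=O
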